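## Retrosynthetic overview

1. The only ring, the γ-lactone, is closed last by forming the C4–C5 bond: an intramolecular chromium-mediated γ-acyloxyallylation of the C4 formyl group by the 1-acyloxy-3,3-dimethylallyl unit of chloride 13. This one step should set C4, C5 (trans) and the 2-methylprop-1-enyl double bond.
2. Feature used: in the lactone ring the ring oxygen O1 sits on the allylic carbon C5, next to the carbinol carbon C4. O1–C5(alkenyl)–C4(OH) is therefore an anti 1,2-diol monoester, the retron of a γ-acyloxyallyl-metal/aldehyde addition; the lactone acyl group (C2, tied to C4 through C3) is the tether and the isobutenyl C=C is the transposed allyl double bond.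
3. Chloride 13 comes from hydroxy acid 9 in three steps: ruthenium-catalysed addition of the CO2H group to 2-methylbut-3-yn-2-ol (enol ester), MnO2 (C4 aldehyde), neutral chlorination of the tertiary allylic alcohol.
4. Acid 9 already holds the E-alkylidene: cross-metathesis of homoallylic acetate 7 with 2-(hydroxymethyl)acrylic acid; C8' is set by Keck allylation of enal 5.
5. Enal 5 comes from nerol by Mitsunobu angeloylation and selenium dioxide oxidation of the (E)-methyl group.

Key step: step 9

## Remarks and assumptions

- Numbering in the text: lactone atoms are O1, C2 (C=O), C3 (alkylidene carbon), C4 (CHOH), C5 (CH–O). Chain atoms carry primes, from the angelate-bearing CH2 (C1') to the alkylidene CH (C10'); C8' is the acetoxy carbon.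
- Assumption: 2-(hydroxymethyl)acrylic acid 8 is taken as commercially available (otherwise one saponification of its commercial ethyl ester).
- Assumption: the sense of induction of the chiral chromium ligand in step 9 cannot be predicted for a new ring closure. The ligand (a known oxazoline–sulfonamide, two steps from valinol) is used as whichever enantiomer delivers 15 in a trial run.

## Route

Step 1
Reactants: 1 nerol, (2Z)-3,7-dimethylocta-2,6-dien-1-ol; 2 angelic acid, (2Z)-2-methylbut-2-enoic acid
Product: 3 neryl angelate, (2Z)-3,7-dimethylocta-2,6-dien-1-yl (2Z)-2-methylbut-2-enoate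
Conditions: PPh3, DIAD, THF, 0 °C to rt
Reagents that add atoms: none
Why: Mitsunobu esterification activates the primary allylic alcohol and not the acid, so the angelate anion displaces the oxyphosphonium group by SN2 and neither the (Z)-angelate nor the (Z)-2,3-alkene should isomerise.

Step 2
Reactants: 3 neryl angelate
Product: 5 (2Z,6E)-3,7-dimethyl-8-oxoocta-2,6-dien-1-yl (2Z)-2-methylbut-2-enoate, via allylic alcohol 4 (not isolated)
Conditions: SeO2 (0.3 equiv), t-BuOOH (3 equiv), salicylic acid (0.1 equiv), CH2Cl2, 0 °C to rt; then MnO2, CH2Cl2, rt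
Reagents that add atoms: tert-butyl hydroperoxide (oxygen source), CC(C)(C)OO; selenium dioxide (oxygen carrier), O=[Se]=O
Why: Selenium dioxide allylic oxidation (ene reaction, then [2,3]-sigmatropic shift) attacks the (E)-methyl group of the electron-rich 6,7-alkene, the 2,3-alkene being deactivated by the allylic ester and the angelate by conjugation, and MnO2 then takes the allylic alcohol 4 in the crude mixture on to the (E)-enal.

Step 3
Reactants: 5 (2Z,6E)-3,7-dimethyl-8-oxoocta-2,6-dien-1-yl (2Z)-2-methylbut-2-enoate
Product: 6 (2Z,6E,8S)-8-hydroxy-3,7-dimethylundeca-2,6,10-trien-1-yl (2Z)-2-methylbut-2-enoate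
Conditions: allylSnBu3 (1.5 equiv), (S)-BINOL (20 mol %), Ti(OiPr)4 (20 mol %), 4 Å MS, CH2Cl2, −20 °C; aq NaHCO3
Reagents that add atoms: allyltributylstannane, C=CC[Sn](CCCC)(CCCC)CCCC
Why: Keck asymmetric allylation, in which the BINOL–titanium Lewis acid binds only the aldehyde and delivers allyl by 1,2-addition to its Si face, so that C8' is set as S under catalyst control ((S)-BINOL is expected to give the (S)-carbinol when the aldehyde substituent outranks allyl).

Step 4
Reactants: 6 (2Z,6E,8S)-8-hydroxy-3,7-dimethylundeca-2,6,10-trien-1-yl (2Z)-2-methylbut-2-enoate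
Product: 7 (2Z,6E,8S)-8-acetoxy-3,7-dimethylundeca-2,6,10-trien-1-yl (2Z)-2-methylbut-2-enoate
Conditions: Ac2O, pyridine, DMAP (cat.), CH2Cl2, 0 °C to rt
Reagents that add atoms: acetic anhydride, CC(=O)OC(C)=O
Why: DMAP-catalysed acylation of the secondary allylic alcohol, which does not touch the stereocentre.

Step 5
Reactants: 7 (2Z,6E,8S)-8-acetoxy-3,7-dimethylundeca-2,6,10-trien-1-yl (2Z)-2-methylbut-2-enoate; 8 2-(hydroxymethyl)prop-2-enoic acid
Product: 9 (2E,5S,6E,10Z)-5-acetoxy-2-(hydroxymethyl)-6,10-dimethyl-12-[(2Z)-2-methylbut-2-enoyloxy]dodeca-2,6,10-trienoic acid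
Conditions: 8 (5 equiv), second-generation Hoveyda–Grubbs catalyst (5 mol %), CH2Cl2, 40 °C
Reagents that add atoms: none
Why: Olefin cross-metathesis of a terminal (type-one) alkene with a 1,1-disubstituted acrylate-type partner in excess, in which the trisubstituted and conjugated alkenes of 7 are inert to the ruthenium carbene and the new trisubstituted alkene should form as the E isomer (chain trans to the carboxyl group), as with methacrylates.

Step 6
Reactants: 9 (2E,5S,6E,10Z)-5-acetoxy-2-(hydroxymethyl)-6,10-dimethyl-12-[(2Z)-2-methylbut-2-enoyloxy]dodeca-2,6,10-trienoic acid; 10 2-methylbut-3-yn-2-ol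
Product: 11 (1Z)-3-hydroxy-3-methylbut-1-en-1-yl (2E,5S,6E,10Z)-5-acetoxy-2-(hydroxymethyl)-6,10-dimethyl-12-[(2Z)-2-methylbut-2-enoyloxy]dodeca-2,6,10-trienoate
Conditions: 10 (3 equiv), Ru(2-methylallyl)2(dppe) (3 mol %), toluene, 45 °C
Reagents that add atoms: none
Why: Ruthenium-catalysed anti-Markovnikov trans-addition of a carboxylic acid to a terminal alkyne through a ruthenium vinylidene, which with propargylic alcohols is known to stop at the (Z)-3-hydroxyalk-1-enyl ester, while the hydroxyl groups do not add.

Step 7
Reactants: 11 (1Z)-3-hydroxy-3-methylbut-1-en-1-yl ester of acid 9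
Product: 12 (1Z)-3-hydroxy-3-methylbut-1-en-1-yl (2E,5S,6E,10Z)-5-acetoxy-2-formyl-6,10-dimethyl-12-[(2Z)-2-methylbut-2-enoyloxy]dodeca-2,6,10-trienoate
Conditions: MnO2 (20 equiv), CH2Cl2, rt; filtration
Reagents that add atoms: none
Why: Heterogeneous MnO2 oxidation is selective for the primary allylic alcohol (the tertiary carbinol cannot be oxidised), and filtration as the only work-up should spare the 2-formyl enoate, whose E geometry (chain cis to the small formyl group) is expected to be the thermodynamically preferred one.

Step 8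
Reactants: 12 (1Z)-3-hydroxy-3-methylbut-1-en-1-yl 2-formyl trienoate
Product: 13 (1Z)-3-chloro-3-methylbut-1-en-1-yl (2E,5S,6E,10Z)-5-acetoxy-2-formyl-6,10-dimethyl-12-[(2Z)-2-methylbut-2-enoyloxy]dodeca-2,6,10-trienoate
Conditions: 1-chloro-N,N,2-trimethylprop-1-en-1-amine (1.2 equiv), CH2Cl2, 0 °C; evaporation, used crude
Reagents that add atoms: 1-chloro-N,N,2-trimethylprop-1-en-1-amine (Ghosez reagent), CC(C)=C(Cl)N(C)C
Why: Chlorination of an alcohol with an α-chloroenamine under neutral conditions, the alkoxyiminium chloride collapsing at the ionisable tertiary allylic carbon, so that no acid or base is present to move the acyl group or touch the aldehyde, and an allylic shift of chloride would not matter for step 9.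

Step 9
Reactants: 13 (1Z)-3-chloro-3-methylbut-1-en-1-yl 2-formyl trienoate
Product: 15 CNP0201198.1, (2Z,6E,8S)-8-acetoxy-10-[(3E,4S,5R)-4-hydroxy-5-(2-methylprop-1-en-1-yl)-2-oxooxolan-3-ylidene]-3,7-dimethyldeca-2,6-dien-1-yl (2Z)-2-methylbut-2-enoate, via allylchromium species 14 (not isolated)
Conditions: CrCl2 (5 equiv), N-[2-(4-isopropyl-4,5-dihydro-1,3-oxazol-2-yl)-6-methylphenyl]methanesulfonamide (5.5 equiv, enantiomer chosen for the configuration of 15), Et3N (5.5 equiv), THF, rt, 1 h; then 13 added over 8 h (final 0.005 M), 0 °C to rt; aq potassium sodium tartrate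
Reagents that add atoms: none
Why: Proposed new method: two equivalents of divalent chromium reduce the allylic C–Cl bond of 13 (electron transfer, then radical capture) to the trivalent σ-allylchromium 14, whose 1,3-metal shift is fast, and the oxygen-bearing allyl terminus C5 adds to the chromium-bound formyl group C4 through a six-membered chair transition state fused to the forming lactone (closure mode 5-exo-trig at the C=O), the allyl double bond moving into the 2-methylprop-1-enyl position. The closest known reactions are the chromium-, zinc- and indium-mediated additions of 3-halopropenyl esters (γ-acyloxyallyl metals) to aldehydes, which give anti 1,2-diol monoesters, the Nozaki–Hiyama crotylation and the chromium allylations with chiral oxazoline–sulfonamide ligands; new are the intramolecular form, in which the acyl group of the reagent belongs to the substrate, and the dimethyl-substituted allyl terminus. Regioselectivity (bond to C5, not to the dimethyl-substituted terminus) is secured by the three-atom tether O1–C2–C3, because bond formation at the other terminus would need a bridged transition state and give a seven-membered enol lactone with a quaternary carbon. The trans relation of C4–OH and C5–alkenyl follows from the chair in which the acyloxy group on C5 and the C3 substituent on C4 are both equatorial, axial groups clashing with the ligands on octahedral chromium, and because 14 equilibrates, any E/Z or allylic isomer of the chloride converges on this one transition state, as in anti-selective crotylations. The absolute configuration (4S,5R) is set by the chiral sulfonamide ligand on chromium, and since C8' is already fixed, the product of attack on the other face is a diastereomer and can be removed. Chemoselectivity comes from the reagent, allylchromium adding only to the aldehyde and not to the ester groups or the alkenes, while slow addition at high dilution keeps the reaction intramolecular.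

## Compound list

1 | nerol, (2Z)-3,7-dimethylocta-2,6-dien-1-ol | OC/C=C(/C)CCC=C(C)C | starting material
2 | angelic acid, (2Z)-2-methylbut-2-enoic acid | C/C=C(/C)C(=O)O | starting material
3 | neryl angelate | C/C=C(/C)C(=O)OC/C=C(/C)CCC=C(C)C | intermediate
4 | (2Z,6E)-8-hydroxy-3,7-dimethylocta-2,6-dien-1-yl (2Z)-2-methylbut-2-enoate | C/C=C(/C)C(=O)OC/C=C(/C)CC/C=C(\C)CO | intermediate (not isolated)
5 | (2Z,6E)-3,7-dimethyl-8-oxoocta-2,6-dien-1-yl (2Z)-2-methylbut-2-enoate | C/C=C(/C)C(=O)OC/C=C(/C)CC/C=C(\C)C=O | intermediate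
6 | (2Z,6E,8S)-8-hydroxy-3,7-dimethylundeca-2,6,10-trien-1-yl (2Z)-2-methylbut-2-enoate | C/C=C(/C)C(=O)OC/C=C(/C)CC/C=C(\C)[C@H](CC=C)O | intermediate
7 | (2Z,6E,8S)-8-acetoxy-3,7-dimethylundeca-2,6,10-trien-1-yl (2Z)-2-methylbut-2-enoate | C/C=C(/C)C(=O)OC/C=C(/C)CC/C=C(\C)[C@H](CC=C)OC(C)=O | intermediate
8 | 2-(hydroxymethyl)prop-2-enoic acid | C=C(CO)C(=O)O | starting material
9 | (2E,5S,6E,10Z)-5-acetoxy-2-(hydroxymethyl)-6,10-dimethyl-12-[(2Z)-2-methylbut-2-enoyloxy]dodeca-2,6,10-trienoic acid | C/C=C(/C)C(=O)OC/C=C(/C)CC/C=C(\C)[C@H](C/C=C(\CO)C(=O)O)OC(C)=O | intermediate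
10 | 2-methylbut-3-yn-2-ol | CC(C)(O)C#C | starting material
11 | (1Z)-3-hydroxy-3-methylbut-1-en-1-yl ester of 9 | C/C=C(/C)C(=O)OC/C=C(/C)CC/C=C(\C)[C@H](C/C=C(\CO)C(=O)O/C=C\C(C)(C)O)OC(C)=O | intermediate
12 | (1Z)-3-hydroxy-3-methylbut-1-en-1-yl (2E,5S,6E,10Z)-5-acetoxy-2-formyl-6,10-dimethyl-12-[(2Z)-2-methylbut-2-enoyloxy]dodeca-2,6,10-trienoate | C/C=C(/C)C(=O)OC/C=C(/C)CC/C=C(\C)[C@H](C/C=C(\C=O)C(=O)O/C=C\C(C)(C)O)OC(C)=O | intermediate
13 | (1Z)-3-chloro-3-methylbut-1-en-1-yl (2E,5S,6E,10Z)-5-acetoxy-2-formyl-6,10-dimethyl-12-[(2Z)-2-methylbut-2-enoyloxy]dodeca-2,6,10-trienoate | C/C=C(/C)C(=O)OC/C=C(/C)CC/C=C(\C)[C@H](C/C=C(\C=O)C(=O)O/C=C\C(C)(C)Cl)OC(C)=O | intermediate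
14 | σ-allylchromium species of trivalent chromium from 13, metal on the dimethyl-substituted carbon, E enol ester (sulfonamide ligand and solvent on chromium not drawn) | C/C=C(/C)C(=O)OC/C=C(/C)CC/C=C(\C)[C@H](C/C=C(\C=O)C(=O)O/C=C/C(C)(C)[Cr](Cl)Cl)OC(C)=O | intermediate (not isolated)
15 | CNP0201198.1, (2Z,6E,8S)-8-acetoxy-10-[(3E,4S,5R)-4-hydroxy-5-(2-methylprop-1-en-1-yl)-2-oxooxolan-3-ylidene]-3,7-dimethyldeca-2,6-dien-1-yl (2Z)-2-methylbut-2-enoate | C/C=C(/C)C(=O)OC/C=C(/C)CC/C=C(\C)[C@H](C/C=C1/C(=O)O[C@H](C=C(C)C)[C@H]1O)OC(C)=O | target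

## Step count and risks

Total step count: 9. Longest linear sequence: 9 steps (1 to 15).

**1. Step 9 (Proposed new method).** What may go wrong: allyl transfer through the wrong terminus or between two molecules, poor face selection at the formyl group under the chiral ligand, or one-electron reduction (pinacol coupling) of the activated enal before the chloride is consumed.

**2. Step 6.** What may go wrong: Markovnikov addition followed by acyl migration to a β-oxo ester, or a 1,5-acyl shift in the (Z)-γ-hydroxy enol ester with loss of the acid. Fallback, from 9 back to 14: TEMPO (cat.) and PhI(OAc)2 in CH2Cl2 oxidise 9 to the formyl acid F1. The chloroenamine of step 8 turns it into the acid chloride F2, which is not isolated and adds to 3-methylbut-2-enal (ZnCl2 cat., CH2Cl2, −20 °C) to give the 1-chloro-3-methylbut-2-en-1-yl ester F3, an allylic isomer of 13. Under the conditions of step 9, F3 should give the same allylchromium 14 and then 15. This fallback also by-passes steps 7 and 8.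

**3. Step 2.** What may go wrong: incomplete conversion, over-oxidation and attack at other allylic positions in the allylic oxidation. Fallback, from 3 back to 5: mCPBA (CH2Cl2, 0 °C) epoxidises the electron-rich 6,7-alkene of 3 to the 6,7-epoxide F4. H5IO6 (THF, water) cleaves it to the aldehyde (2Z)-3-methyl-6-oxohex-2-en-1-yl (2Z)-2-methylbut-2-enoate F5. A Wittig reaction of F5 with 2-(triphenylphosphoranylidene)propanal (toluene, 90 °C) gives the (E)-enal 5.

## Further compounds

F1 | step 6 | (2E,5S,6E,10Z)-5-acetoxy-2-formyl-6,10-dimethyl-12-[(2Z)-2-methylbut-2-enoyloxy]dodeca-2,6,10-trienoic acid | C/C=C(/C)C(=O)OC/C=C(/C)CC/C=C(\C)[C@H](C/C=C(\C=O)C(=O)O)OC(C)=O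
F2 | step 6 | acid chloride of F1 | C/C=C(/C)C(=O)OC/C=C(/C)CC/C=C(\C)[C@H](C/C=C(\C=O)C(Cl)=O)OC(C)=O
F3 | step 6 | 1-chloro-3-methylbut-2-en-1-yl ester of F1 (both configurations at the chlorine-bearing carbon) | C/C=C(/C)C(=O)OC/C=C(/C)CC/C=C(\C)[C@H](C/C=C(\C=O)C(=O)OC(Cl)C=C(C)C)OC(C)=O
F4 | step 2 | (2Z)-5-(3,3-dimethyloxiran-2-yl)-3-methylpent-2-en-1-yl (2Z)-2-methylbut-2-enoate (racemic epoxide) | C/C=C(/C)C(=O)OC/C=C(/C)CCC1OC1(C)C
F5 | step 2 | (2Z)-3-methyl-6-oxohex-2-en-1-yl (2Z)-2-methylbut-2-enoate | C/C=C(/C)C(=O)OC/C=C(/C)CCC=O
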